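The earlier runs and the new flask come from a simulation with constants of no real substance, and the scatter is random.

The zeta run was still gaining at its last reading, 18.3% after 15.0 h, so it showed me no stopping point. Oak had to be bracketed.

| setting | beta | zeta | ash | oak |
|---|---|---|---|---|
| free monomer | 0.20 M | 0.78 M | 0.39 M | 0.39 M |
| transfer agent | 0.0117 M | 0.0117 M | 0.0117 M | 0.0117 M |
| pre-initiator | 3.9 mM | 3.9 mM | 3.9 mM | 3.9 mM |
| temperature | 95 °C | 115 °C | 100 °C | 130 °C |
| remark | run made earlier | run made earlier |  |  |
| time |  |  | 50 h | 50 h |

| run | time / h | monomer in chains / % |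
|---|---|---|
| beta | 2.00 | 0 |
| beta | 6.00 | 0 |
| beta | 10.0 | 0.8 |
| beta | 15.0 | 1.4 |
| beta | 25.0 | 2.6 |
| beta | 30.0 | 3.9 |
| zeta | 2.50 | 1.8 |
| zeta | 5.00 | 3.9 |
| zeta | 8.00 | 8.4 |
| zeta | 10.0 | 11.4 |
| zeta | 12.0 | 14.4 |
| zeta | 15.0 | 18.3 |

(standard deviation of a reading: 0.3 percentage points)

- the flask that comes out highest in amount of monomer in chains, in percent of the free monomer charged, or "all alike" when all lie within 1.5 percentage points (ash / oak / all alike)
- monomer in chains at the end, in percent of the free monomer charged, ash
- monomer in chains at the end, in percent of the free monomer charged, oak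



I measured each run by its log-loss, ln([free monomer] charged / [free monomer] left), which grows in a straight line as long as the loss is first order in free monomer with a steady rate constant. Between 5.00 h and 15.0 h, zeta gained 0.0162 /h. Beta, from 10.0 h to 30.0 h, gained 0.00159 /h, so zeta ran about ten times faster. These are readings and carry their scatter.

The two runs differ in free monomer as well as temperature, but I chose to treat the factor as an effect of temperature. Carrying it on to 130 °C gave me the full-speed slope, a pseudo-first-order constant of 0.0928 /h. Held for 50 h with nothing slowing it, it put oak at 99.0%, my upper bound.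

The lower bound needed an assumption: that whatever drives the growth in chains dies away in the flask. If that dying sped up with heat as much as growth did, the ratio of the two rates stayed the same and the clock dropped out. On that assumption, and with first order in free monomer, I put oak no lower than the 18.3% zeta held at its last reading, a log-loss worth 2.18 h at full speed. For ash, the same factor and beta's lag gave me 12.0%.

The forecast chose oak, with ash at 13% and oak at 75% (range 40% to 97%), the oak figure inside my bracket, and said of the possible brakes: “Neither effect can be seen in these data”. On my slope, its oak figure is worth 14.9 h at full speed.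

The flasks gave ash 14.6% and oak 40.0%, so oak came out highest.

    pre-initiator ⇌ initiator (K = 0.940, k = 0.0400 /h, Ea = 118 kJ/mol, ΔH = −40.0 kJ/mol)
    free monomer + living end → monomer in chains + living end, rate k2*[living end]*[free monomer] (k = 2.90 /M/h, Ea = 98.0 kJ/mol)
    initiator → spent initiator (k = 0.0470 /h, Ea = 117 kJ/mol)
    living end + transfer agent → dead chain (kL = 3.10 /M/h, Ea = 70.0 kJ/mol)
    free monomer + initiator → living end + monomer in chains (k = 1.10 /M/h, Ea = 68.0 kJ/mol)
    (constants at 100 °C)

Oak already held 38.9% in chains at 25.0 h, with 0.0148% of its pre-initiator left. Divided by the full-speed slope, its final log-loss is 5.51 h of the 50 h. The neighbour like oak but charged with 0.016 M of pre-initiator reached 96.7%, which is 36.6 h at the same slope.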